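**Plan**

1. The retrosynthesis cuts the two palmitate C–O bonds, then C11=C12 and C11'=C12' (Wittig; two C15 phosphonium salts on a C10 dialdehyde), then C9–C10 and C7=C8 of each half, back to one ring ester per half.
2. Both rings come from one racemic keto ester, 8, whose ring is cut at C2–C3 and C5–C6. The feature used: the gem-dimethyl carbon C1 lies between C2 and C6, and C6 carries the one-carbon branch C7, so tying C7 back to C2 gives 3,3-dimethylcyclobutanone, in which C2 and C6 are the two α-carbons of one carbonyl; crotonoyl chloride supplies C3, C4, C5 and the C5 methyl.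
3. Forward: an enamine α,α'-annulation closes the six-membered ring as a bridged bicyclo[3.1.1]heptanedione; methoxide then cuts the temporary C2–C7 bond so that C7 becomes the ester, and dehydrogenation gives enone 8.
4. Stereochemistry: hydride sets C3/C6 trans (substrate control) and a lipase splits the racemate. Alcohol 11 keeps both centres and becomes the ε ring (3'R,6'R); the antipodal acetate 12 loses C6 on double-bond migration and becomes the (3R) β ring (same spatial arrangement at C3, changed descriptor), so both antipodes are used.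
5. Each ring ester is taken to its C15 phosphonium salt (aldehyde, HWE to the ionone, vinyl Grignard, PPh3·HBr); the chain is joined β-C15 + C10 to C25, then + ε-C15 to lutein, then double palmitoylation. E geometry comes from the HWE steps and thermal equilibration after each Wittig step.

Key step: step 2

Remark: carotenoid locants are used for atoms (ring C1 to C6, chain from C7, primed in the ε half); 1, 17 and 27 are taken as purchasable; centres that are erased later (in 5 to 8, and the C9 carbinols of 20 and 25) are carried as mixtures.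

**Step 1**
Reactants: 1 3,3-dimethylcyclobutan-1-one; 2 pyrrolidine
Product: 3 1-(3,3-dimethylcyclobut-1-en-1-yl)pyrrolidine
Conditions: 2 (1.5 equiv), 4 Å molecular sieves, pentane, 0 °C to rt; filter, distil
Reagents that add atoms: none
Why: Enamine formation by condensation of the ketone with a secondary amine (the sieves take up the water); the two α-carbons of 1 (C2 and C6) are equivalent, so one enamine forms and no stereocentre arises.

**Step 2**
Reactants: 3; 4 (E)-but-2-enoyl chloride (crotonoyl chloride)
Product: 6 racemic 4,7,7-trimethylbicyclo[3.1.1]heptane-2,6-dione, via bridged iminium chloride 5 (not isolated)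
Conditions: 4 (1.05 equiv), dry MeCN, 0 °C then reflux; then H2O, NaOAc/AcOH buffer, 0 °C to rt
Reagents that add atoms: water, O
Why: N-Acylation of enamine 3 gives an N-acyl enammonium ion whose [3,3]-sigmatropic shift (aza-Claisen type, equivalent to conjugate C-alkylation) joins the enamine β-carbon C6 to the crotonyl β-carbon C5 and leaves a ketene tethered to a four-ring iminium; proton loss at C2 then gives the enamine on the other flank, and its attack on the ketene carbon C3 closes the six-membered carbocycle C1–C6 as iminium 5, which water hydrolyses to 6. The closest known reaction type is the enamine α,α'-annulation of cycloalkanone enamines with α,β-unsaturated acid chlorides, which gives bridged bicyclic 1,3-diones. The ring closure is a 6-exo-dig attack of the enamine carbon on the ketene across the 1,3-positions of the cyclobutane, so a bicyclo[3.1.1]heptane results. The new stereocentres (C5 and the bridgeheads C2 and C6) form as a racemate under no control, which is acceptable because C2 becomes CH2 in step 3, C5 becomes sp2 in step 4 and C6 is fixed by the resolution in step 6 or erased in step 7. The step needs C5 on the first α-carbon and C3 on the second, and one annulation only: the order of events (sigmatropic C–C bond first, acylation second) fixes the regiochemistry, the symmetry of 1 and the quaternary C1 leave no other enolisable site, and the bridgehead iminium 5 cannot form a further enamine.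

**Step 3**
Reactants: 6
Product: 7 methyl 2,6,6-trimethyl-4-oxocyclohexane-1-carboxylate (racemic; both relative configurations)
Conditions: NaOMe (0.2 equiv), MeOH, 0 °C to rt; AcOH
Reagents that add atoms: methanol, CO
Why: Retro-Claisen cleavage of a non-enolisable 1,3-diketone: methoxide adds to the strained four-ring carbonyl C7 and the C7–C2 bond breaks to the enolate of the six-ring ketone, which releases the cyclobutanone and bridging strain and turns C7 into the ester on C6 while C2 becomes CH2; the stereocentres that remain (C5, C6) are uncontrolled and are removed or reset in steps 4 to 6.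

**Step 4**
Reactants: 7
Product: 8 methyl 2,6,6-trimethyl-4-oxocyclohex-2-ene-1-carboxylate (racemic)
Conditions: IBX (2-iodoxybenzoic acid, 2 equiv), DMSO/toluene, 75 °C
Reagents that add atoms: none
Why: IBX dehydrogenation of a ketone to the enone through its enol; the quaternary C1 blocks the C2 side, so the alkene can only form as C4=C5, which also removes the C5 stereocentre.

**Step 5**
Reactants: 8
Product: 9 methyl (1RS,4RS)-4-hydroxy-2,6,6-trimethylcyclohex-2-ene-1-carboxylate (racemic trans alcohol)
Conditions: Li[HB(sBu)3] (1.1 equiv), THF, −78 °C; aq. NH4Cl; chromatography (removes any cis alcohol)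
Reagents that add atoms: none
Why: 1,2-Reduction of a β,β-disubstituted cyclohexenone by a bulky trialkylborohydride; hydride should come from the face away from the pseudoaxial C1 methyl of the enone envelope, which places the new C3 hydroxyl trans to the pseudoaxial C6 ester, so the relative configuration is set by the substrate and the product is racemic.

**Step 6**
Reactants: 9; 10 vinyl acetate
Product: 11 methyl (1R,4R)-4-hydroxy-2,6,6-trimethylcyclohex-2-ene-1-carboxylate (unreacted alcohol) and 12 methyl (1S,4S)-4-acetoxy-2,6,6-trimethylcyclohex-2-ene-1-carboxylate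
Conditions: Candida antarctica lipase B (immobilised), 10 (3 equiv), tBuOMe, 30 °C, stopped at half conversion; chromatography
Reagents that add atoms: none
Why: Lipase-catalysed kinetic resolution by irreversible acyl transfer from an enol ester; by the empirical size rule for secondary alcohols (CH2–CMe2 arm large, vinylic arm medium) the enzyme should acetylate the (4S) antipode and leave the (4R) one, so the absolute configuration of C3' and C6' in 11 and of the carbinol centre in 12 comes from the enzyme.

**Step 7**
Reactants: 12
Product: 14 methyl (4R)-4-hydroxy-2,6,6-trimethylcyclohex-1-ene-1-carboxylate, via free hydroxy ester 13 (not isolated)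
Conditions: NaOMe (0.3 equiv), MeOH, 60 °C
Reagents that add atoms: none
Why: Methoxide-catalysed transesterification frees the hydroxyl (13) and reversible deprotonation at C6, which is α to the ester and allylic, moves the double bond to C5=C6 (base-mediated isomerisation to the conjugated, tetrasubstituted alkene as the thermodynamic isomer); the C6 centre is erased on purpose, the carbinol centre is not touched, and its unchanged spatial arrangement is the (3R) configuration of the β ring.

**Step 8**
Reactants: 14
Product: 15 (1R)-4-(hydroxymethyl)-3,5,5-trimethylcyclohex-3-en-1-ol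
Conditions: iBu2AlH (3.5 equiv), CH2Cl2, −78 °C to 0 °C; aq. KNaC4H4O6 (potassium sodium tartrate)
Reagents that add atoms: none
Why: Hydride reduction of the conjugated ester to the allylic alcohol with iBu2AlH (1,2-selective; one extra equivalent is used up by the hydroxyl); no stereocentre is affected.

**Step 9**
Reactants: 15
Product: 16 (4R)-4-hydroxy-2,6,6-trimethylcyclohex-1-ene-1-carbaldehyde
Conditions: activated MnO2 (excess), CH2Cl2, rt
Reagents that add atoms: none
Why: Selective oxidation of an allylic alcohol by MnO2: the primary allylic alcohol becomes the aldehyde while the saturated secondary C3 alcohol is not oxidised.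

**Step 10**
Reactants: 16; 17 dimethyl (2-oxopropyl)phosphonate
Product: 18 (3E)-4-[(4R)-4-hydroxy-2,6,6-trimethylcyclohex-1-en-1-yl]but-3-en-2-one [(3R)-3-hydroxy-β-ionone]
Conditions: 17 (1.5 equiv), LiCl, DBU, MeCN, rt to 50 °C
Reagents that add atoms: none
Why: Horner–Wadsworth–Emmons olefination with a β-keto phosphonate under LiCl/amine conditions; the stabilised phosphonate anion gives the (7E) enone and the aldehyde has no α-hydrogen, so no stereocentre is at risk.

**Step 11**
Reactants: 18; 19 vinylmagnesium bromide
Product: 20 (1E)-1-[(4R)-4-hydroxy-2,6,6-trimethylcyclohex-1-en-1-yl]-3-methylpenta-1,4-dien-3-ol (both C9 epimers)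
Conditions: 19 (3 equiv), THF, −20 °C to 0 °C; aq. NH4Cl
Reagents that add atoms: none
Why: Grignard 1,2-addition of the vinyl group to the ketone of the dienone (the excess reagent covers the free hydroxyl); the new C9 carbinol forms as both epimers, which does not matter because this centre is ionised in step 12.

**Step 12**
Reactants: 20; 21 triphenylphosphonium bromide (PPh3·HBr)
Product: 22 [(2E,4E)-5-[(4R)-4-hydroxy-2,6,6-trimethylcyclohex-1-en-1-yl]-3-methylpenta-2,4-dien-1-yl]triphenylphosphonium bromide
Conditions: 21 (1.05 equiv), MeOH, rt; precipitation from EtOAc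
Reagents that add atoms: none
Why: Acid ionises the tertiary bis-allylic alcohol and PPh3 captures the pentadienyl cation at its unhindered terminus (SN1 substitution with allylic transposition), giving the conjugated dienyl phosphonium salt with the 9E geometry as the more stable one; the homoallylic C3 alcohol does not ionise.

**Step 13**
Reactants: 11
Product: 23 (1R,4R)-4-hydroxy-2,6,6-trimethylcyclohex-2-ene-1-carbaldehyde
Conditions: iBu2AlH (2.2 equiv), toluene, −78 °C; MeOH at −78 °C, then aq. KNaC4H4O6; used at once
Reagents that add atoms: none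
Why: Partial reduction of a hindered ester with iBu2AlH at low temperature: the tetrahedral aluminium alkoxide is stable at −78 °C and gives the aldehyde only on cold quench; C6' keeps its configuration because no base is present that could enolise the β,γ-unsaturated aldehyde.

**Step 14**
Reactants: 23; 17
Product: 24 (3E)-4-[(1R,4R)-4-hydroxy-2,6,6-trimethylcyclohex-2-en-1-yl]but-3-en-2-one [(3R,6R)-3-hydroxy-α-ionone]
Conditions: 17 (1.5 equiv), LiCl, iPr2NEt, MeCN, 0 °C to rt
Reagents that add atoms: none
Why: Horner–Wadsworth–Emmons olefination with a β-keto phosphonate under mild LiCl/amine conditions, chosen so that the α-stereocentre C6' of the aldehyde is not epimerised; the stabilised phosphonate gives the (7'E) enone.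

**Step 15**
Reactants: 24; 19
Product: 25 (1E)-1-[(1R,4R)-4-hydroxy-2,6,6-trimethylcyclohex-2-en-1-yl]-3-methylpenta-1,4-dien-3-ol (both C9' epimers)
Conditions: 19 (3 equiv), THF, −20 °C to 0 °C; aq. NH4Cl
Reagents that add atoms: none
Why: Grignard 1,2-addition of the vinyl group to the enone carbonyl; the new C9' carbinol forms as both epimers and is ionised in step 16, while C3' and C6' are not touched.

**Step 16**
Reactants: 25; 21
Product: 26 [(2E,4E)-5-[(1R,4R)-4-hydroxy-2,6,6-trimethylcyclohex-2-en-1-yl]-3-methylpenta-2,4-dien-1-yl]triphenylphosphonium bromide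
Conditions: 21 (1.0 equiv), MeOH, 0 °C, short reaction time; precipitation from EtOAc
Reagents that add atoms: none
Why: Same SN1 substitution with allylic transposition as in step 12; at 0 °C the tertiary bis-allylic alcohol should ionise much faster than the secondary allylic C3' alcohol, so the ε ring stereocentres are kept.

**Step 17**
Reactants: 22; 27 (2E,4E,6E)-2,7-dimethylocta-2,4,6-trienedial
Product: 28 (3R)-3-hydroxy-12'-apo-β-caroten-12'-al (all-E)
Conditions: 27 (3 equiv), NaOMe (1.1 equiv), MeOH/CH2Cl2, 0 °C to rt; then heptane, 80 °C (Z to E); chromatography, excess 27 recovered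
Reagents that add atoms: none
Why: Wittig olefination of the allylic phosphorus ylide with one formyl group of the dialdehyde used in excess (mono-olefination); the new C11=C12 bond forms as an E/Z mixture that is equilibrated by heat to the E isomer.

**Step 18**
Reactants: 28; 26
Product: 29 (3R,3'R,6'R)-β,ε-carotene-3,3'-diol (lutein, all-E)
Conditions: 26 (1.2 equiv), NaOMe (1.3 equiv), MeOH/CH2Cl2, rt, dark; then EtOAc, reflux (Z to E); crystallisation
Reagents that add atoms: none
Why: Wittig olefination of the ylide from 26 with the polyenal 28 forms the C11'=C12' bond; the Z isomer is converted by heat to the all-E polyene, and none of the three stereocentres is involved.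

**Step 19**
Reactants: 29; 30 hexadecanoyl chloride (palmitoyl chloride)
Product: 31 helenien, (3R,3'R,6'R)-β,ε-carotene-3,3'-diyl dihexadecanoate
Conditions: 30 (2.5 equiv), pyridine (5 equiv), DMAP (0.1 equiv), CH2Cl2, 0 °C to rt, dark, N2
Reagents that add atoms: none
Why: Acylation of both secondary alcohols with the acid chloride under pyridine/DMAP nucleophilic catalysis; the C–O bonds of C3 and C3' are not broken, so both configurations are retained.

**Compound list**

1 | 3,3-dimethylcyclobutan-1-one | CC1(C)CC(=O)C1 | starting material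
2 | pyrrolidine | C1CCNC1 | starting material
3 | 1-(3,3-dimethylcyclobut-1-en-1-yl)pyrrolidine | CC1(C)CC(=C1)N1CCCC1 | intermediate
4 | (E)-but-2-enoyl chloride | C/C=C/C(=O)Cl | starting material
5 | 1-(4,7,7-trimethyl-2-oxobicyclo[3.1.1]heptan-6-ylidene)pyrrolidin-1-ium chloride (racemic, not isolated) | CC1CC(=O)C2C(=[N+]3CCCC3)C1C2(C)C.[Cl-] | intermediate
6 | 4,7,7-trimethylbicyclo[3.1.1]heptane-2,6-dione (racemic, C4 epimers) | CC1CC(=O)C2C(=O)C1C2(C)C | intermediate
7 | methyl 2,6,6-trimethyl-4-oxocyclohexane-1-carboxylate (racemic, cis and trans) | COC(=O)C1C(C)CC(=O)CC1(C)C | intermediate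
8 | methyl 2,6,6-trimethyl-4-oxocyclohex-2-ene-1-carboxylate (racemic) | COC(=O)C1C(C)=CC(=O)CC1(C)C | intermediate
9 | methyl (1RS,4RS)-4-hydroxy-2,6,6-trimethylcyclohex-2-ene-1-carboxylate (racemate, both antipodes written) | COC(=O)[C@H]1C(C)=C[C@H](O)CC1(C)C.COC(=O)[C@@H]1C(C)=C[C@@H](O)CC1(C)C | intermediate
10 | vinyl acetate | CC(=O)OC=C | starting material
11 | methyl (1R,4R)-4-hydroxy-2,6,6-trimethylcyclohex-2-ene-1-carboxylate | COC(=O)[C@H]1C(C)=C[C@H](O)CC1(C)C | intermediate
12 | methyl (1S,4S)-4-acetoxy-2,6,6-trimethylcyclohex-2-ene-1-carboxylate | COC(=O)[C@@H]1C(C)=C[C@@H](OC(C)=O)CC1(C)C | intermediate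
13 | methyl (1S,4S)-4-hydroxy-2,6,6-trimethylcyclohex-2-ene-1-carboxylate (not isolated) | COC(=O)[C@@H]1C(C)=C[C@@H](O)CC1(C)C | intermediate
14 | methyl (4R)-4-hydroxy-2,6,6-trimethylcyclohex-1-ene-1-carboxylate | O[C@@H]1CC(C)=C(C(=O)OC)C(C)(C)C1 | intermediate
15 | (1R)-4-(hydroxymethyl)-3,5,5-trimethylcyclohex-3-en-1-ol | O[C@@H]1CC(C)=C(CO)C(C)(C)C1 | intermediate
16 | (4R)-4-hydroxy-2,6,6-trimethylcyclohex-1-ene-1-carbaldehyde | O[C@@H]1CC(C)=C(C=O)C(C)(C)C1 | intermediate
17 | dimethyl (2-oxopropyl)phosphonate | COP(=O)(CC(C)=O)OC | starting material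
18 | (3E)-4-[(4R)-4-hydroxy-2,6,6-trimethylcyclohex-1-en-1-yl]but-3-en-2-one | O[C@@H]1CC(C)=C(/C=C/C(C)=O)C(C)(C)C1 | intermediate
19 | vinylmagnesium bromide | C=C[Mg]Br | starting material
20 | (1E)-1-[(4R)-4-hydroxy-2,6,6-trimethylcyclohex-1-en-1-yl]-3-methylpenta-1,4-dien-3-ol (C9 epimers) | O[C@@H]1CC(C)=C(/C=C/C(C)(O)C=C)C(C)(C)C1 | intermediate
21 | triphenylphosphonium bromide | [Br-].c1ccc(cc1)[PH+](c1ccccc1)c1ccccc1 | starting material
22 | [(2E,4E)-5-[(4R)-4-hydroxy-2,6,6-trimethylcyclohex-1-en-1-yl]-3-methylpenta-2,4-dien-1-yl]triphenylphosphonium bromide | O[C@@H]1CC(C)=C(/C=C/C(C)=C/C[P+](c2ccccc2)(c2ccccc2)c2ccccc2)C(C)(C)C1.[Br-] | intermediate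
23 | (1R,4R)-4-hydroxy-2,6,6-trimethylcyclohex-2-ene-1-carbaldehyde | O=C[C@H]1C(C)=C[C@H](O)CC1(C)C | intermediate
24 | (3E)-4-[(1R,4R)-4-hydroxy-2,6,6-trimethylcyclohex-2-en-1-yl]but-3-en-2-one | CC(=O)/C=C/[C@H]1C(C)=C[C@H](O)CC1(C)C | intermediate
25 | (1E)-1-[(1R,4R)-4-hydroxy-2,6,6-trimethylcyclohex-2-en-1-yl]-3-methylpenta-1,4-dien-3-ol (C9' epimers) | C=CC(C)(O)/C=C/[C@H]1C(C)=C[C@H](O)CC1(C)C | intermediate
26 | [(2E,4E)-5-[(1R,4R)-4-hydroxy-2,6,6-trimethylcyclohex-2-en-1-yl]-3-methylpenta-2,4-dien-1-yl]triphenylphosphonium bromide | [Br-].c1ccc(cc1)[P+](c1ccccc1)(c1ccccc1)C/C=C(C)/C=C/[C@H]1C(C)=C[C@H](O)CC1(C)C | intermediate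
27 | (2E,4E,6E)-2,7-dimethylocta-2,4,6-trienedial | O=C/C(C)=C/C=C/C=C(C)/C=O | starting material
28 | (3R)-3-hydroxy-12'-apo-β-caroten-12'-al | O[C@@H]1CC(C)=C(/C=C/C(C)=C/C=C/C(C)=C/C=C/C=C(C)/C=O)C(C)(C)C1 | intermediate
29 | (3R,3'R,6'R)-β,ε-carotene-3,3'-diol (lutein) | O[C@@H]1CC(C)=C(/C=C/C(C)=C/C=C/C(C)=C/C=C/C=C(C)/C=C/C=C(C)/C=C/[C@H]2C(C)=C[C@H](O)CC2(C)C)C(C)(C)C1 | intermediate
30 | hexadecanoyl chloride | CCCCCCCCCCCCCCCC(=O)Cl | starting material
31 | helenien | CCCCCCCCCCCCCCCC(=O)O[C@@H]1CC(C)=C(/C=C/C(C)=C/C=C/C(C)=C/C=C/C=C(C)/C=C/C=C(C)/C=C/[C@H]2C(C)=C[C@H](OC(=O)CCCCCCCCCCCCCCC)CC2(C)C)C(C)(C)C1 | target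

**Count**

Total steps: 19. Longest linear sequence: 15 steps (steps 1 to 12, then 17 to 19).

**Steps most likely to fail**

Step 2. The strained cyclobutenyl enamine may oligomerise, or the first C–C bond may form without the second ring closure across the four-membered ring. Fallback: the two bonds are made one after the other from 1 without an enamine. The lithium enolate of 1 (LiN(iPr)2, THF, −78 °C) should add to methyl (E)-but-2-enoate in a Michael reaction to give methyl 3-(3,3-dimethyl-2-oxocyclobutyl)butanoate F1 (C5–C6 bond). NaOMe in MeOH/toluene at 60 °C should then bring about the intramolecular Claisen condensation from C2 onto the ester (C2–C3 bond), and the same methoxide opens the bridged dione as in step 3. The sequence sets out from 1 and comes back to the route at 7.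

Step 5. Poor facial selectivity of hydride delivery would give much cis alcohol, or conjugate reduction could compete. Fallback: reagent control in place of substrate control, from 8. Corey–Bakshi–Shibata reduction of racemic 8 with the (S)-oxazaborolidine (S)-1-methyl-3,3-diphenyltetrahydro-1H,3H-pyrrolo[1,2-c][1,3,2]oxazaborole and catecholborane (toluene, −78 °C) should reduce both antipodes to the (4R) carbinol. This gives 11 from the (1R) ketone and the cis alcohol methyl (1S,4R)-4-hydroxy-2,6,6-trimethylcyclohex-2-ene-1-carboxylate F2 from the (1S) ketone. After chromatographic separation, F2 is inverted at the carbinol by a Mitsunobu reaction with acetic acid (PPh3, DIAD, THF) to acetate 12. The fallback sets out from 8 and comes back at 11 and 12, leaving out 9 and step 6.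

Step 13. Over-reduction to the primary alcohol, or loss of the C6' configuration through enolisation of the β,γ-unsaturated aldehyde, may occur. Fallback from 11: protect, reduce fully and re-oxidise.
- Silylation (tBuMe2SiCl, imidazole, DMF) gives methyl (1R,4R)-4-[(tert-butyldimethylsilyl)oxy]-2,6,6-trimethylcyclohex-2-ene-1-carboxylate F3.
- LiAlH4 (Et2O, 0 °C) gives [(1R,4R)-4-[(tert-butyldimethylsilyl)oxy]-2,6,6-trimethylcyclohex-2-en-1-yl]methanol F4.
- Dess–Martin oxidation (NaHCO3 buffer, CH2Cl2) gives (1R,4R)-4-[(tert-butyldimethylsilyl)oxy]-2,6,6-trimethylcyclohex-2-ene-1-carbaldehyde F5.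
- The olefination of step 14 with 17 gives (3E)-4-[(1R,4R)-4-[(tert-butyldimethylsilyl)oxy]-2,6,6-trimethylcyclohex-2-en-1-yl]but-3-en-2-one F6.
- Desilylation (Bu4NF, AcOH, THF) gives 24, where the fallback comes back to the route.

**Further compounds**

F1 | step 2 | methyl 3-(3,3-dimethyl-2-oxocyclobutyl)butanoate (racemic, both diastereomers) | COC(=O)CC(C)C1C(=O)CC1(C)C
F2 | step 5 | methyl (1S,4R)-4-hydroxy-2,6,6-trimethylcyclohex-2-ene-1-carboxylate | COC(=O)[C@@H]1C(C)=C[C@H](O)CC1(C)C
F3 | step 13 | methyl (1R,4R)-4-[(tert-butyldimethylsilyl)oxy]-2,6,6-trimethylcyclohex-2-ene-1-carboxylate | COC(=O)[C@H]1C(C)=C[C@H](O[Si](C)(C)C(C)(C)C)CC1(C)C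
F4 | step 13 | [(1R,4R)-4-[(tert-butyldimethylsilyl)oxy]-2,6,6-trimethylcyclohex-2-en-1-yl]methanol | OC[C@H]1C(C)=C[C@H](O[Si](C)(C)C(C)(C)C)CC1(C)C
F5 | step 13 | (1R,4R)-4-[(tert-butyldimethylsilyl)oxy]-2,6,6-trimethylcyclohex-2-ene-1-carbaldehyde | O=C[C@H]1C(C)=C[C@H](O[Si](C)(C)C(C)(C)C)CC1(C)C
F6 | step 13 | (3E)-4-[(1R,4R)-4-[(tert-butyldimethylsilyl)oxy]-2,6,6-trimethylcyclohex-2-en-1-yl]but-3-en-2-one | CC(=O)/C=C/[C@H]1C(C)=C[C@H](O[Si](C)(C)C(C)(C)C)CC1(C)C
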